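**Retrosynthetic overview**
1. Target ⇒ cut the chromone C2–CH2 bond: 5-hydroxy-7-methoxychromone 10 plus (R)-epoxy ester 7, joined in the last step by a blue-light cobaloxime C2–H β-hydroxyalkylation. The carbinol carbon is the untouched epoxide carbon.
2. 7 ⇒ (R)-1,2-epoxy-5-hexene 4 plus methyl acrylate 5 (cross-metathesis, then hydrogenation); 4 ⇒ (R)-epichlorohydrin 1 plus allylmagnesium chloride 2.
3. 10 ⇒ 2',6'-dihydroxy-4'-methoxyacetophenone 8 plus DMF-DMA.
4. Ring order: oxirane re-closed (step 1), pyranone ring closed (step 3), no ring formed in the coupling (step 4).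

Assumption: 1, 2, 5 and 8 are taken as catalogue materials. The target SMILES corresponds to the (R)-alcohol, which requires (R)-epichlorohydrin.

**Step 1**
Reactants: 1 (R)-epichlorohydrin; 2 allylmagnesium chloride
Product: 4 (R)-2-(but-3-en-1-yl)oxirane, via (R)-1-chlorohex-5-en-2-ol 3 (not isolated)
Conditions: 2 (1.1 equiv), CuI (2 mol %), THF, −30 → 0 °C; then aq NaOH, rt; distil
Reagents that add atoms: none
Why: Cu-catalysed Grignard opening of the epoxide at its unsubstituted CH2 (faster than SN2 at C–Cl), then Williamson-type closure of the chlorohydrin with NaOH; the C–O bond at the stereocentre is never broken, so (R)-1 gives (R)-4.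

**Step 2**
Reactants: 4 (R)-2-(but-3-en-1-yl)oxirane; 5 methyl acrylate
Product: 7 methyl (R)-5-(oxiran-2-yl)pentanoate, via methyl (E)-5-[(R)-oxiran-2-yl]pent-2-enoate 6 (not isolated)
Conditions: Hoveyda–Grubbs II (2 mol %), 5 (3 equiv), CH2Cl2, 40 °C; concentrate; then 10% Pd/C, H2 (1 atm), EtOAc, rt
Reagents that add atoms: none
Why: Olefin cross-metathesis of a terminal alkene with methyl acrylate gives the E-enoate with loss of ethylene, and the conjugated C=C is then hydrogenated over Pd/C under mild conditions that leave the aliphatic terminal epoxide and its stereocentre intact.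

**Step 3**
Reactants: 8 1-(2,6-dihydroxy-4-methoxyphenyl)ethan-1-one
Product: 10 5-hydroxy-7-methoxy-4H-chromen-4-one, via (E)-1-(2,6-dihydroxy-4-methoxyphenyl)-3-(dimethylamino)prop-2-en-1-one 9 (not isolated)
Conditions: DMF-DMA (2 equiv), toluene, 90 °C; then AcOH, 100 °C
Reagents that add atoms: N,N-dimethylformamide dimethyl acetal, COC(OC)N(C)C
Why: Enaminone condensation at the acetyl CH3, then acid-promoted intramolecular addition–elimination (loss of Me2NH) by one of the two equivalent ortho-phenols closes the pyranone; the symmetry of 8 fixes the 5-OH/7-OMe pattern.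

**Step 4**
Reactants: 7 methyl (R)-5-(oxiran-2-yl)pentanoate; 10 5-hydroxy-7-methoxy-4H-chromen-4-one
Product: 11 methyl (R)-6-hydroxy-7-(5-hydroxy-7-methoxy-4-oxo-4H-chromen-2-yl)heptanoate (Penithochromone O)
Conditions: 7 (1 equiv), 10 (2 equiv), Co(dmgH)2(py)Cl (10 mol %), Zn dust (20 mol %), iPr2NEt (1 equiv), MeCN–MeOH 4:1, 450 nm LEDs, 25 °C
Reagents that add atoms: none
Why: Proposed new method: cobaloxime(I), formed from the Co(III) precatalyst by Zn, opens epoxide 7 by SN2 at the terminal CH2 (the C–O bond at the stereocentre is not touched, so the (R) centre from 1 is carried over) to give a 2-hydroxyalkyl–Co(III) species; blue light homolyses its Co–C bond, the primary β-hydroxyalkyl radical adds to C2 (the enone β-carbon) of the hydrogen-bond-activated chromone 10, and Co(II) removes the C2–H of the resulting C3 α-keto radical (dehydrocobaltation) to restore the chromone and give Co(III)–H, which iPr2NEt deprotonates back to Co(I) while the ammonium protonates the next alkoxide, so the coupling is redox-neutral with no co-product; the closest known reaction types are the visible-light cobaloxime alkyl-Heck-type coupling of alkyl halides with styrenes and acrylates and the Co(I) ring opening of terminal epoxides at the less hindered carbon to give alkyl radicals, neither shown for an epoxide adding to a chromone C2–H bond.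

**Compound list**
1 | (R)-epichlorohydrin [(R)-2-(chloromethyl)oxirane] | ClC[C@H]1CO1 | starting material
2 | allylmagnesium chloride | C=CC[Mg]Cl | starting material
3 | (R)-1-chlorohex-5-en-2-ol | ClC[C@H](O)CCC=C | intermediate (not isolated)
4 | (R)-2-(but-3-en-1-yl)oxirane [(R)-1,2-epoxy-5-hexene] | C=CCC[C@@H]1CO1 | intermediate
5 | methyl acrylate | C=CC(=O)OC | starting material
6 | methyl (E)-5-[(R)-oxiran-2-yl]pent-2-enoate | COC(=O)/C=C/CC[C@@H]1CO1 | intermediate (not isolated)
7 | methyl (R)-5-(oxiran-2-yl)pentanoate | COC(=O)CCCC[C@@H]1CO1 | intermediate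
8 | 1-(2,6-dihydroxy-4-methoxyphenyl)ethan-1-one | CC(=O)c1c(O)cc(OC)cc1O | starting material
9 | (E)-1-(2,6-dihydroxy-4-methoxyphenyl)-3-(dimethylamino)prop-2-en-1-one | CN(C)/C=C/C(=O)c1c(O)cc(OC)cc1O | intermediate (not isolated)
10 | 5-hydroxy-7-methoxy-4H-chromen-4-one | COc1cc(O)c2c(c1)occc2=O | intermediate
11 | methyl (R)-6-hydroxy-7-(5-hydroxy-7-methoxy-4-oxo-4H-chromen-2-yl)heptanoate (Penithochromone O) | COC(=O)CCCC[C@@H](O)Cc1cc(=O)c2c(O)cc(OC)cc2o1 | target

**Totals**
Total step count: 4 (steps 1, 2 and 4 linear; step 3 on the convergent branch).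
Longest linear sequence: 3 steps (1 → 2 → 4).

**Three steps most likely to fail**

Step 4 (proposed new coupling). Likely failure modes are isomerisation of the 2-hydroxyalkyl–cobalt species to the methyl ketone, slow radical addition to the vinylogous-ester C2, and reductive interception giving the chromanone. The fallback uses known chemistry and builds the pyranone ring on the side chain instead. It sets out from 7: Yamaguchi alkynylation with lithium (trimethylsilyl)acetylide and BF3·OEt2 (THF, −78 °C) opens the epoxide at CH2 to give methyl (R)-6-hydroxy-9-(trimethylsilyl)non-8-ynoate F1. K2CO3 in MeOH removes the silyl group to give methyl (R)-6-hydroxynon-8-ynoate F2. Commercial 3,5-dimethoxyphenol is ortho-iodinated (BnMe3N·ICl2, NaHCO3, CH2Cl2–MeOH) to 2-iodo-3,5-dimethoxyphenol F3. Pd-catalysed carbonylative Sonogashira annulation of F2 with F3 (PdCl2(dppf), CO, Et2NH, 120 °C) gives methyl (R)-7-(5,7-dimethoxy-4-oxo-4H-chromen-2-yl)-6-hydroxyheptanoate F4. BCl3 (CH2Cl2, −78 → 0 °C) cleaves only the peri 5-O-methyl, and the sequence comes back to the route at 11.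

Step 2 (one-pot cross-metathesis and hydrogenation). Ru residues may poison the Pd, or the epoxide may be partly hydrogenolysed. The fallback replaces metathesis and hydrogenation by oxidative cleavage. It sets out from 1: Cu-catalysed opening with pent-4-en-1-ylmagnesium bromide gives (R)-1-chlorooct-7-en-2-ol F5, which NaOH closes to (R)-2-(hex-5-en-1-yl)oxirane F6. Ozonolysis in methanolic NaOH (O3, NaOH/MeOH, CH2Cl2, −78 °C) converts the terminal alkene directly into the methyl ester, and the sequence comes back to the route at 7.

Step 3 (DMF-DMA on a substrate with two free phenols). O-methylation by the acetal or incomplete cyclisation may occur. The fallback uses a formate Claisen condensation instead of the enaminone. It sets out from 8: NaH (4 equiv) and ethyl formate in THF C-formylate the acetyl group to give, after quench, the cyclic hemiacetal 2,5-dihydroxy-7-methoxychroman-4-one F7. Warming in AcOH with catalytic HCl dehydrates it, and the sequence comes back to the route at 10.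

**Further compounds**
F1 | step 4 | methyl (R)-6-hydroxy-9-(trimethylsilyl)non-8-ynoate | COC(=O)CCCC[C@@H](O)CC#C[Si](C)(C)C
F2 | step 4 | methyl (R)-6-hydroxynon-8-ynoate | COC(=O)CCCC[C@@H](O)CC#C
F3 | step 4 | 2-iodo-3,5-dimethoxyphenol | COc1cc(O)c(I)c(OC)c1
F4 | step 4 | methyl (R)-7-(5,7-dimethoxy-4-oxo-4H-chromen-2-yl)-6-hydroxyheptanoate | COC(=O)CCCC[C@@H](O)Cc1cc(=O)c2c(OC)cc(OC)cc2o1
F5 | step 2 | (R)-1-chlorooct-7-en-2-ol | ClC[C@H](O)CCCCC=C
F6 | step 2 | (R)-2-(hex-5-en-1-yl)oxirane | C=CCCCC[C@@H]1CO1
F7 | step 3 | 2,5-dihydroxy-7-methoxychroman-4-one | COc1cc(O)c2C(=O)CC(O)Oc2c1
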